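(The earlier runs and the new flask were computed for substances that don't exist, and the scatter is random.)

**The flask.** I decided to hand over the teal flask with one number read from the earlier runs. Teal holds X and G with catalyst E, and its Z is wanted at 130 h.

| flask | X | G | E | time |
|---|---|---|---|---|
| amber | 0.200 M | 0.160 M | 0.0100 M |  |
| red | 0.120 M | 0.0800 M | 0.0100 M |  |
| green | 0.600 M | 0.160 M | 0.0100 M |  |
| teal | 0.200 M | 0.480 M | 0.0100 M | 130 h |

| run | time / h | [Z] / M |
|---|---|---|
| amber run | 22 | 0.0216 |
| amber run | 43 | 0.0325 |
| amber run | 65 | 0.0385 |
| amber run | 87 | 0.0396 |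
| amber run | 110 | 0.0412 |
| amber run | 130 | 0.0414 |
| red run | 22 | 0.0089 |
| red run | 43 | 0.0122 |
| red run | 65 | 0.0156 |
| red run | 87 | 0.0172 |
| red run | 110 | 0.0180 |
| red run | 130 | 0.0183 |
| green run | 22 | 0.0493 |
| green run | 43 | 0.0647 |
| green run | 65 | 0.0719 |
| green run | 87 | 0.0745 |
| green run | 110 | 0.0749 |
| green run | 130 | 0.0754 |

(scatter of a reading: 6 × 10⁻⁴ M)

- Overall: X + G -> Z, with E as catalyst.
- Constant volume, constant temperature.
- A reading of a species includes what of it is bound.
- An order is taken over about fifteen percent of the charge, up and down.

- the power of [X] that the first rate follows, about the charge of the amber run; measure it at two percent of X made into Z (one fixed amount of Z, the same in the runs compared)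
- the power of [G] that the first rate follows, about the charge of the amber run; measure it at two percent of X made into Z
- Z in the teal run at 130 h, as a share of the X charged

**What I read.** Amber levelled at 0.0414 M of Z, below its 0.160 M of G, and its last step of 0.200 mM was smaller than the scatter. Its first reading stood at 52.2% of that level, which gives τ = 29.8 h. This fading time τ, in which the gap to the level shrinks by a factor e, also gives the first rate as level over τ, here 0.00139 M h⁻¹. The same reading gives green 20.7 h, shorter than amber.

**Teal's state.** Teal has amber's X and 3.00 times its G. I took the first rate as rising in step with G. With amber's τ, Z at 130 h would be 62.1% of the X charged, but green, charged with more X than amber, read a shorter τ. With green's τ I expected 43.2%. Do not scale amber's level by the G charge.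

**The forecast.** It held that “either the reaction reaches equilibrium or the catalyst dies”. It gave orders of 0.82 in X and 0.82 in G, and 41% for teal, within 35% to 47%, a little below mine.

**The result.** The orders came out at 0.94 in X and 0.97 in G, and teal gave 27.2%. The steps were:

    E + X ⇌ EX (8.388 L mol⁻¹ h⁻¹, 8.928 h⁻¹)
    EX + G → Z + E (6.984 L mol⁻¹ h⁻¹)
    Z + G → L (0.08964 L mol⁻¹ h⁻¹)
    G → Ja (0.01440 h⁻¹)

**One reason.** Amber's first rate raised by the G order gives an estimate for teal of 0.00401 M h⁻¹, so its 27.2%, read as a level, means a τ of 13.6 h, shorter than green's. The main reason is the loss of Z to L through Z + G → L. The same teal run without that step reaches 66.1% at 130 h, which read the same way is a τ of 33.0 h against amber's 29.8 h.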